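The meeting had to decide what to do with Thursday's flask at 2.5 h: take one of the options below, or leave it alone.

the same everywhere: starting material 0.044 M; added ligand 2.6 mM
- Thursday's: partner 2.5 equiv; second substrate 2 equiv; protic impurity 0.88 mM; free catalyst 2.6 mol%; the very flask that is asked about, followed so far
- Tuesday's: partner 2.5 equiv; second substrate 2 equiv; protic impurity 0.88 mM; free catalyst 1.7 mol%; run made earlier
- flask: partner 2.50 equiv; second substrate 2.00 equiv; protic impurity 0.880 mM; free catalyst 2.6 mol%; time 2.5 h

| run | time / min | target / % | starting material / % |
|---|---|---|---|
| Thursday's | 8.00 | 40.3 | 60.1 |
| Thursday's | 12.0 | 48.2 | 51.8 |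
| Thursday's | 20.0 | 55.0 | 44.7 |
| Thursday's | 30.0 | 61.2 | 39.9 |
| Thursday's | 50.0 | 63.7 | 36.8 |
| Thursday's | 90.0 | 65.6 | 33.7 |
| Tuesday's | 1.33 | 8.4 | 92.3 |
| Tuesday's | 4.00 | 18.5 | 80.8 |
| Tuesday's | 8.00 | 29.2 | 70.5 |
| Tuesday's | 12.0 | 36.0 | 63.7 |
| Tuesday's | 15.0 | 40.5 | 59.5 |
| Tuesday's | 20.0 | 45.7 | 55.7 |

(each reading ± 0.5 percentage points)

- gamma: at 2.5 h add free catalyst, 50.0% of the amount charged, then wait 50 min
- alpha: at 2.5 h take out 90% of the target then present, then wait 50 min
- zeta: at 2.5 h add partner, 100% of the amount charged, then wait 50 min
- eta: change nothing and wait 50 min more

* target, in percent of the starting material first charged, at 2.5 h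
* which option adds most target ("none" when 2 percentage points or less is all one gets) (gamma / alpha / zeta / eta / none)
* target present, with what was taken out counted in, in percent of the starting material first charged, after gamma
* target present, with what was taken out counted in, in percent of the starting material first charged, after eta

- removed target is counted in
- the analysis behind the earlier runs scatters by 0.5 percentage points, standard deviation
- additions bring no volume worth counting

**Minutes.** The minute-taker counted in one quantity: at Thursday's last reading, 1.09 is the reach of the catalyst charge, the natural log of starting material charged over starting material left. The minute-taker argued that a catalyst dying on its own clock gives, at equal times, reaches in the ratio of the loadings, whereas a surviving catalyst gives that ratio in the clocks at equal conversion. At 12.0 min the reaches stand at 1.46 and the loadings at 1.53. The clocks, from 15.0 min on Tuesday against 8.00 min on Thursday, give 1.88. The minute-taker therefore read Thursday's stop as the catalyst's, with the partner as a correction.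

The reckoning ran as follows. Gamma's half charge buys half of 1.09, scaled by partner now over partner on average. If the second substrate has kept pace with the starting material, the fraction of partner left is 0.213. The added reach is then 0.191, worth 5.9 percentage points of target. Zeta multiplies whatever rate remains, and reach moved 0.0880 in the last 40.0 min. The minute-taker's choice was gamma.

The forecast differed, naming zeta, with 66.7% now, 67.5% after gamma and 67.1% after waiting. Its author argued: “The likeliest reading is that the partner is running out, with the second substrate consuming it in parallel, while the catalyst survives.”

**Result.**

    free catalyst → spent catalyst (k = 0.00199 s⁻¹)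
    free catalyst + added ligand ⇌ idle complex, settled at all times (K = 760 M⁻¹)
    second substrate + partner + free catalyst → free catalyst + second product (k = 26.2 M⁻² s⁻¹)
    second substrate + protic impurity → quenched substrate (k = 9.87 M⁻¹ s⁻¹)
    starting material + partner + free catalyst → free catalyst + target (k = 33.9 M⁻² s⁻¹)

The flask stands at 66.6% at 2.5 h, and gamma is best, reaching 73.3%, a gain of 6.7 points against 0.16 points for zeta; waiting gives 66.7%. At 150 min, 99.8% of the catalyst charged stood as spent catalyst while 28.1% of the partner was still free. With that partner put into the reach, the half charge gives 73.7% of target.

On the neighbour with 0.018 M of starting material, partner and catalyst are taken to shrink with the charge. Reach is then 1.09 times the square of 0.409, scaled for average partner with 73% left there, which gives 0.246 and 21.8% of target. The computed neighbour gives 26.3%.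

The earlier runs and the new flask were computed from invented constants, and the scatter is random.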